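A direct plan would buy all three rings as orcinol-type arenes and join them ester by ester. A benzyl-protected orsellinic acid would be coupled with a ring A phenol and debenzylated to the A–B diphenol A2. Ring C would come last, by palladium-catalysed carbonylation of the aryl iodide A1 onto the 4-hydroxyl of A2, giving the benzyl ether A3 and, after hydrogenolysis, the target. Its weakest steps would be:
- the iodination leading to A1, because three ring positions are open and the most crowded one is needed;
- the carbonylative aroylation of A2, which needs CO insertion at a di-ortho-substituted aryl–palladium bond, a choice between two phenols and survival of two aryl esters, all on the most valuable material;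
- the protecting-group traffic, in which several benzylations and hydrogenolyses form no skeletal bond.

**Plan of the new route**
The retrosynthesis cuts ring B itself, at C1–C2 and C5–C6 (C1 bears the carboxyl, C2 the OH, C4 the aroyloxy group, C6 the CH3). Ring B is a resorcylate: C2–C5, with oxygen on C2 and C4, are the carbons of acetoacetate, and C1, C6, the methyl and the carboxyl are those of but-2-ynoic acid; both ester links of the target end on this ring. Rings A and C are bought as arenes: ring A is esterified with the ynoic acid, ring C is placed on the enol oxygen of methyl acetoacetate, and ring B arises last, between them, by Diels–Alder benzannulation. No arene is iodinated, no two-phenol depside is acylated, nothing is carbonylated late, and the single silyl protecting group falls in the work-up of the key step.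

Key step: step 8

Remark on the chemistry: enol ester 13 is expected as an E/Z mixture. Both isomers give the same diene 14, so this geometry and that of the ketene acetal in 14 are left open. The target has no stereocentre.

**Ring A dienophile**

Step 1
Reactants: 1 methyl 2-methoxy-6-methylbenzoate
Product: 3 methyl 4-hydroxy-2-methoxy-6-methylbenzoate, via aryl pinacol boronate 2 (not isolated)
Conditions: B2pin2 (1.0 equiv), [Ir(OMe)(cod)]2 (1.5 mol %, cod = 1,5-cyclooctadiene), 4,4'-di-tert-butyl-2,2'-bipyridine (3 mol %), THF, 80 °C; evaporate; then KHSO5 (as Oxone), acetone/H2O, rt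
Reagents that add atoms: potassium peroxymonosulfate, [K+].[O-]S(=O)(=O)OO
Why: Iridium-catalysed aromatic C–H borylation is sterically controlled and should occur at C4, the only ring C–H of this 1,2,3-trisubstituted arene without an ortho substituent, and the crude boronate is oxidised to the phenol in the same flask (one-pot borylation/oxidation).

Step 2
Reactants: 3 methyl 4-hydroxy-2-methoxy-6-methylbenzoate; 4 but-2-ynoic acid
Product: 5 methyl 4-(but-2-ynoyloxy)-2-methoxy-6-methylbenzoate
Conditions: DCC, DMAP (5 mol %), CH2Cl2, 0 °C → rt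
Reagents that add atoms: none
Why: Steglich esterification of the only phenol with but-2-ynoic acid proceeds under neutral carbodiimide activation, which leaves the triple bond and the methyl ester untouched.

**Ring C diene**

Step 3
Reactants: 6 methyl 2,4-dihydroxy-6-methylbenzoate
Product: 7 methyl 2-hydroxy-4-methoxy-6-methylbenzoate
Conditions: MeI (1.05 equiv), K2CO3, acetone, reflux
Reagents that add atoms: iodomethane, CI
Why: Williamson etherification with one equivalent of iodomethane and a weak base should take place at the 4-OH only, because the 2-OH is less acidic and hydrogen-bonded to the ester carbonyl.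

Step 4
Reactants: 7 methyl 2-hydroxy-4-methoxy-6-methylbenzoate
Product: 8 2-hydroxy-4-methoxy-6-methylbenzoic acid
Conditions: KOH, DMSO/H2O (4:1), 90 °C; then aq. HCl, 0 °C
Reagents that add atoms: potassium hydroxide, [K+].[OH-]
Why: Saponification of the di-ortho-substituted methyl ester needs hot hydroxide in aqueous DMSO, which the aryl methyl ether tolerates, and cold acidification limits decarboxylation of the electron-rich salicylic acid.

Step 5
Reactants: 8 2-hydroxy-4-methoxy-6-methylbenzoic acid
Product: 10 2-[(tert-butyldimethylsilyl)oxy]-4-methoxy-6-methylbenzoic acid, via bis-silylated acid 9 (not isolated)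
Conditions: t-BuMe2SiCl (2.5 equiv), imidazole, DMF, 40 °C; then AcOH/THF/H2O, rt
Reagents that add atoms: tert-butyl(chloro)dimethylsilane, CC(C)(C)[Si](C)(C)Cl
Why: Silylation of both acidic groups followed by selective hydrolysis of the far more labile silyl ester leaves the acid with its ortho phenol masked as a silyl ether (protection), so that the phenol can neither interfere with the acid chloride nor add to the enol ester made next.

Step 6
Reactants: 10 2-[(tert-butyldimethylsilyl)oxy]-4-methoxy-6-methylbenzoic acid; 11 methyl acetoacetate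
Product: 13 methyl 3-({2-[(tert-butyldimethylsilyl)oxy]-4-methoxy-6-methylbenzoyl}oxy)but-2-enoate, via aroyl chloride 12 (not isolated)
Conditions: (COCl)2, cat. DMF, CH2Cl2, 0 °C → rt; evaporate; then 11 (1.5 equiv), Et3N, DMAP (10 mol %), CH2Cl2, 0 °C → rt
Reagents that add atoms: none
Why: Acid chloride formation is followed by O-acylation of the amine-generated enolate of the β-keto ester, which the hard, hindered aroyl chloride should attack on oxygen, and the resulting enol ester fixes the ring C acyl group on the future O4 of ring B.

Step 7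
Reactants: 13 methyl 3-({2-[(tert-butyldimethylsilyl)oxy]-4-methoxy-6-methylbenzoyl}oxy)but-2-enoate
Product: 14 4-methoxy-4-[(trimethylsilyl)oxy]buta-1,3-dien-2-yl 2-[(tert-butyldimethylsilyl)oxy]-4-methoxy-6-methylbenzoate
Conditions: LiN(i-Pr)2 (1.15 equiv), THF, −78 °C; Me3SiCl, −78 °C → rt; evaporate, pentane, filter under Ar; used crude
Reagents that add atoms: chlorotrimethylsilane, C[Si](C)(C)Cl
Why: γ-Deprotonation of the 3-oxygenated crotonate by a lithium amide at low temperature and O-silylation of the extended dienolate should give the 1-methoxy-1-silyloxydiene (the standard preparation of ketene acetal dienes), the di-ortho-substituted aroyl carbonyl being shielded against the base.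

**Ring B last**

Step 8
Reactants: 14 4-methoxy-4-[(trimethylsilyl)oxy]buta-1,3-dien-2-yl 2-[(tert-butyldimethylsilyl)oxy]-4-methoxy-6-methylbenzoate (2 equiv); 5 methyl 4-(but-2-ynoyloxy)-2-methoxy-6-methylbenzoate
Product: 17 methyl 4-({2-hydroxy-4-[(2-hydroxy-4-methoxy-6-methylbenzoyl)oxy]-6-methylbenzoyl}oxy)-2-methoxy-6-methylbenzoate, via cyclohexa-1,4-diene cycloadduct 15 (not isolated), via bis-silyl tridepside 16 (not isolated)
Conditions: toluene, 110–130 °C, sealed tube; then Bu4NF/AcOH (1:1), THF, 0 °C
Reagents that add atoms: none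
Why: Proposed new method: the electron-rich 1,1,3-trioxygenated diene 14 should add to the aryl ynoate 5 in a normal-demand, probably asynchronous (4+2) cycloaddition in which the CH2 terminus (largest HOMO coefficient, future C5) bonds to the methyl-bearing β-carbon (future C6) and the ketene acetal carbon (future C2) to the α-carbon (future C1), after which the cyclohexa-1,4-diene 15 aromatises by 1,4-loss of methanol. The closest known reaction type is the Diels–Alder benzannulation of 1-alkoxy-1-silyloxy- and 1,1-dialkoxy-3-silyloxybuta-1,3-dienes with 2-alkynoates, β-alkyl-substituted ones included, which gives 6-alkylresorcylates with this orientation; the case here differs in that the C3 oxygen of the diene carries an aroyl group in place of silicon. Ring B is closed intermolecularly by forming C1–C2 and C5–C6, and no stereocentre remains, because the one formed at C2 of 15 is lost on aromatisation. The step needs regioselectivity, which the matched polarisation of the two partners secures, and survival of one enol ester and two aryl esters, which neutral thermal conditions, the di-ortho substitution of the ring C carbonyl and the excess of diene (it scavenges the methanol set free) should allow. The aroyloxy group makes the diene less electron-rich than its silyloxy analogue, which the electron-poor aryl ester of 5 and heating should offset. Buffered fluoride then removes both silyl groups of 16, so that the target is released without a separate deprotection step.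

**Compound list**

1 | methyl 2-methoxy-6-methylbenzoate | COC(=O)c1c(C)cccc1OC | starting material
2 | methyl 2-methoxy-6-methyl-4-(4,4,5,5-tetramethyl-1,3,2-dioxaborolan-2-yl)benzoate (not isolated) | COC(=O)c1c(C)cc(B2OC(C)(C)C(C)(C)O2)cc1OC | intermediate
3 | methyl 4-hydroxy-2-methoxy-6-methylbenzoate | COC(=O)c1c(C)cc(O)cc1OC | intermediate
4 | but-2-ynoic acid | CC#CC(=O)O | starting material
5 | methyl 4-(but-2-ynoyloxy)-2-methoxy-6-methylbenzoate | COC(=O)c1c(C)cc(OC(=O)C#CC)cc1OC | intermediate
6 | methyl 2,4-dihydroxy-6-methylbenzoate | COC(=O)c1c(C)cc(O)cc1O | starting material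
7 | methyl 2-hydroxy-4-methoxy-6-methylbenzoate | COC(=O)c1c(C)cc(OC)cc1O | intermediate
8 | 2-hydroxy-4-methoxy-6-methylbenzoic acid | Cc1cc(OC)cc(O)c1C(=O)O | intermediate
9 | tert-butyldimethylsilyl 2-[(tert-butyldimethylsilyl)oxy]-4-methoxy-6-methylbenzoate (not isolated) | Cc1cc(OC)cc(O[Si](C)(C)C(C)(C)C)c1C(=O)O[Si](C)(C)C(C)(C)C | intermediate
10 | 2-[(tert-butyldimethylsilyl)oxy]-4-methoxy-6-methylbenzoic acid | Cc1cc(OC)cc(O[Si](C)(C)C(C)(C)C)c1C(=O)O | intermediate
11 | methyl acetoacetate (methyl 3-oxobutanoate) | COC(=O)CC(C)=O | starting material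
12 | 2-[(tert-butyldimethylsilyl)oxy]-4-methoxy-6-methylbenzoyl chloride (not isolated) | Cc1cc(OC)cc(O[Si](C)(C)C(C)(C)C)c1C(=O)Cl | intermediate
13 | methyl 3-({2-[(tert-butyldimethylsilyl)oxy]-4-methoxy-6-methylbenzoyl}oxy)but-2-enoate (E/Z mixture) | COC(=O)C=C(C)OC(=O)c1c(C)cc(OC)cc1O[Si](C)(C)C(C)(C)C | intermediate
14 | 4-methoxy-4-[(trimethylsilyl)oxy]buta-1,3-dien-2-yl 2-[(tert-butyldimethylsilyl)oxy]-4-methoxy-6-methylbenzoate | C=C(OC(=O)c1c(C)cc(OC)cc1O[Si](C)(C)C(C)(C)C)C=C(OC)O[Si](C)(C)C | intermediate
15 | methyl 4-{[4-({2-[(tert-butyldimethylsilyl)oxy]-4-methoxy-6-methylbenzoyl}oxy)-6-methoxy-2-methyl-6-[(trimethylsilyl)oxy]cyclohexa-1,4-diene-1-carbonyl]oxy}-2-methoxy-6-methylbenzoate (racemic, not isolated) | COC(=O)c1c(C)cc(OC(=O)C2=C(C)CC(OC(=O)c3c(C)cc(OC)cc3O[Si](C)(C)C(C)(C)C)=CC2(OC)O[Si](C)(C)C)cc1OC | intermediate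
16 | methyl 4-{[4-({2-[(tert-butyldimethylsilyl)oxy]-4-methoxy-6-methylbenzoyl}oxy)-2-methyl-6-[(trimethylsilyl)oxy]benzoyl]oxy}-2-methoxy-6-methylbenzoate (not isolated) | COC(=O)c1c(C)cc(OC(=O)c2c(C)cc(OC(=O)c3c(C)cc(OC)cc3O[Si](C)(C)C(C)(C)C)cc2O[Si](C)(C)C)cc1OC | intermediate
17 | methyl 4-({2-hydroxy-4-[(2-hydroxy-4-methoxy-6-methylbenzoyl)oxy]-6-methylbenzoyl}oxy)-2-methoxy-6-methylbenzoate | COC(=O)c1c(C)cc(OC(=O)c2c(C)cc(OC(=O)c3c(C)cc(OC)cc3O)cc2O)cc1OC | target

Total step count: 8. Longest linear sequence: 6 steps (steps 3, 4, 5, 6, 7, 8).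

**Steps most likely to fail**

1. Step 8. The acyloxy diene may decompose by desilylation or acyl transfer faster than it adds to the β-methyl ynoate, so that no cycloadduct forms. The fallback uses known reactions only, sets out from acid 10 and phenol 3 and returns at 17. Acid 10 would be converted into chloride 12 as in step 6 and used to acylate the free 4-hydroxyl of commercial 2,4-dihydroxy-6-methylbenzaldehyde (Et3N, cat. DMAP, CH2Cl2; the 2-hydroxyl is tied up by the aldehyde) to give 4-formyl-3-hydroxy-5-methylphenyl 2-[(tert-butyldimethylsilyl)oxy]-4-methoxy-6-methylbenzoate F1. Pinnick oxidation (NaClO2, NaH2PO4, 2-methylbut-2-ene, t-BuOH/H2O) would give 4-({2-[(tert-butyldimethylsilyl)oxy]-4-methoxy-6-methylbenzoyl}oxy)-2-hydroxy-6-methylbenzoic acid F2. Carbodiimide esterification of F2 with 3 (DCC, toluene) would give methyl 4-{[4-({2-[(tert-butyldimethylsilyl)oxy]-4-methoxy-6-methylbenzoyl}oxy)-2-hydroxy-6-methylbenzoyl]oxy}-2-methoxy-6-methylbenzoate F3, and Bu4NF/AcOH would release 17.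

2. Step 7. The amide base may attack the enol ester, or the dienolate may lose the aroate before it is silylated. The fallback sets out from acid 10 and returns at 14. Ruthenium-catalysed Markovnikov addition of 10 to methyl but-3-ynoate ([RuCl2(p-cymene)]2, P(4-ClC6H4)3, cat. DMAP, toluene, 60 °C) would give the non-conjugated enol ester methyl 3-({2-[(tert-butyldimethylsilyl)oxy]-4-methoxy-6-methylbenzoyl}oxy)but-3-enoate F4. Its doubly activated CH2 group would be converted into the same diene by soft enolisation (Et3N, Me3SiOTf, Et2O, 0 °C), so that no lithium amide meets the enol ester.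

3. Step 6. The acetoacetate enolate may be acylated on carbon instead of oxygen, or the hindered chloride may hydrolyse before it reacts. The fallback sets out from acid 10 and returns at 13: amine-catalysed conjugate addition of the carboxylic acid to methyl buta-2,3-dienoate (cat. Et3N or DABCO, MeCN, rt). The C–O bond is then made at the enol carbon, so acylation on carbon cannot occur; no new compound is needed.

**Further compounds**

F1 | step 8 | 4-formyl-3-hydroxy-5-methylphenyl 2-[(tert-butyldimethylsilyl)oxy]-4-methoxy-6-methylbenzoate | Cc1cc(OC)cc(O[Si](C)(C)C(C)(C)C)c1C(=O)Oc1cc(C)c(C=O)c(O)c1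
F2 | step 8 | 4-({2-[(tert-butyldimethylsilyl)oxy]-4-methoxy-6-methylbenzoyl}oxy)-2-hydroxy-6-methylbenzoic acid | Cc1cc(OC)cc(O[Si](C)(C)C(C)(C)C)c1C(=O)Oc1cc(C)c(C(=O)O)c(O)c1
F3 | step 8 | methyl 4-{[4-({2-[(tert-butyldimethylsilyl)oxy]-4-methoxy-6-methylbenzoyl}oxy)-2-hydroxy-6-methylbenzoyl]oxy}-2-methoxy-6-methylbenzoate | COC(=O)c1c(C)cc(OC(=O)c2c(C)cc(OC(=O)c3c(C)cc(OC)cc3O[Si](C)(C)C(C)(C)C)cc2O)cc1OC
F4 | step 7 | methyl 3-({2-[(tert-butyldimethylsilyl)oxy]-4-methoxy-6-methylbenzoyl}oxy)but-3-enoate | COC(=O)CC(=C)OC(=O)c1c(C)cc(OC)cc1O[Si](C)(C)C(C)(C)C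
F0 | step 6 | none | none
A1 | direct plan | 1-(benzyloxy)-2-iodo-5-methoxy-3-methylbenzene | COc1cc(C)c(I)c(OCc2ccccc2)c1
A2 | direct plan | methyl 4-[(2,4-dihydroxy-6-methylbenzoyl)oxy]-2-methoxy-6-methylbenzoate | COC(=O)c1c(C)cc(OC(=O)c2c(C)cc(O)cc2O)cc1OC
A3 | direct plan | methyl 4-[(4-{[2-(benzyloxy)-4-methoxy-6-methylbenzoyl]oxy}-2-hydroxy-6-methylbenzoyl)oxy]-2-methoxy-6-methylbenzoate | COC(=O)c1c(C)cc(OC(=O)c2c(C)cc(OC(=O)c3c(C)cc(OC)cc3OCc3ccccc3)cc2O)cc1OC
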